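**Plan**

- Retrosynthesis: both C1–O(C9) ester bonds of the 20-membered diolide are cut first, giving one C1–C10 hydroxy acid used twice. Then the C5–C6 bond is cut (alkylzinc plus a (2Z,4Z)-5-iodo-2-methylpentadienoate), then oxazole C4–C5 and O1–C2 (seven-membered lactone plus LiCH2NC).
- Enabling feature: C6–C10 and oxazole C5 are six contiguous carbons that fold into a cyclohexane on which the C8 methyl and the C9 oxygen are trans. Oxazole C5 is at the carboxyl level and C6 carries oxygen, so the chain is the Baeyer–Villiger lactone of (3R,4R)-3-silyloxy-4-methylcyclohexanone.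
- Forward order: cyclohexane (from 4-methylanisole), then oxepanone, then the oxazole with opening of the lactone, then chain extension by Negishi coupling, then the 20-membered ring by cyclodimerising lactonisation.
- Stereochemistry: C8 and C9 come from one reagent-controlled syn hydroboration (trans on the ring is syn in the chain) and are not touched again. The 2Z alkene comes from a Still–Gennari olefination and the 4Z alkene from ethyl (Z)-3-iodoacrylate, both carried through the coupling with retention.

Key step: step 8

Assumption: the facial sense of monoisopinocampheylborane is taken from simple 1-methylcycloalkenes, where the (+)-α-pinene-derived reagent gives (1S,2S)-trans-2-methylcycloalkanols, so the (−)-α-pinene-derived reagent is specified for the (7R,8R) alcohol; each half of the diolide is numbered C1 (ester carbonyl) to C10 (CH2 carrying the oxazole) and the oxazole atoms are O1, C2, N3, C4, C5.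

**Route**

Step 1
Reactants: 1 4-methylanisole
Product: 2 1-methoxy-4-methylcyclohexa-1,4-diene
Conditions: Li, liquid NH3, THF, t-BuOH, −78 °C → −33 °C
Reagents that add atoms: none
Why: Birch reduction of an anisole gives the 2,5-dihydro isomer, leaving the methoxy and methyl groups on two isolated double bonds so that the masked ketone carbon and the trisubstituted alkene are differentiated.

Step 2
Reactants: 2 1-methoxy-4-methylcyclohexa-1,4-diene
Product: 3 8-methyl-1,4-dioxaspiro[4.5]dec-7-ene
Conditions: HOCH2CH2OH, TsOH·H2O (cat.), CH2Cl2, 0 °C → rt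
Reagents that add atoms: ethylene glycol, OCCO
Why: Acid-catalysed acetal exchange, in which C-protonation of the enol ether gives an oxocarbenium ion that the diol captures with loss of methanol, while the non-conjugated trisubstituted alkene should neither migrate nor hydrate under these mild conditions.

Step 3
Reactants: 3 8-methyl-1,4-dioxaspiro[4.5]dec-7-ene
Product: 5 (7R,8R)-8-methyl-1,4-dioxaspiro[4.5]decan-7-ol, via dialkylborane 4 (not isolated)
Conditions: IpcBH2 [from (−)-α-pinene, preformed solution], Et2O, −25 °C; then NaOH, H2O2, THF/H2O, 0 °C → rt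
Reagents that add atoms: hydrogen peroxide, OO
Why: Asymmetric hydroboration–oxidation, in which boron adds to the less substituted alkene carbon C7 and hydrogen to C8 on the same face chosen by the isopinocampheyl group and oxidation proceeds with retention, so the trans alcohol and both stereocentres (later C9 and C8) are set by the reagent, and any minor enantiomer carried forward should end mainly in a separable diastereomeric heterodimer at step 14.

Step 4
Reactants: 5 (7R,8R)-8-methyl-1,4-dioxaspiro[4.5]decan-7-ol
Product: 6 tert-butyldimethyl{[(7R,8R)-8-methyl-1,4-dioxaspiro[4.5]decan-7-yl]oxy}silane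
Conditions: TBSCl, imidazole, DMF, rt
Reagents that add atoms: tert-butyldimethylsilyl chloride, CC(C)(C)[Si](C)(C)Cl
Why: Imidazole-promoted silylation of a secondary alcohol gives an ether that should survive the later peracid, organolithium, zinc and palladium conditions.

Step 5
Reactants: 6 tert-butyldimethyl{[(7R,8R)-8-methyl-1,4-dioxaspiro[4.5]decan-7-yl]oxy}silane
Product: 7 (3R,4R)-3-(tert-butyldimethylsilyloxy)-4-methylcyclohexan-1-one
Conditions: pyridinium p-toluenesulfonate (cat.), acetone/H2O, 50 °C
Reagents that add atoms: water, O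
Why: Acid-catalysed hydrolysis of the dioxolane (acetal exchange in wet acetone) under a weakly acidic buffer should keep the secondary silyl ether and avoid β-elimination from the β-silyloxy ketone.

Step 6
Reactants: 7 (3R,4R)-3-(tert-butyldimethylsilyloxy)-4-methylcyclohexan-1-one
Product: 8 (4R,5R)-4-(tert-butyldimethylsilyloxy)-5-methyloxepan-2-one
Conditions: mCPBA, CH2Cl2, 0 °C → rt
Reagents that add atoms: 3-chloroperbenzoic acid, OOC(=O)c1cccc(Cl)c1
Why: Baeyer–Villiger oxidation, in which the C6 methylene should migrate in preference to C2 because the electron-withdrawing silyloxy group on C3 lowers the migratory aptitude of the adjacent C2, so the new oxygen lands on the future C6 of the target and the two stereocentres are untouched.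

Step 7
Reactants: 9 N-methylformamide
Product: 10 methyl isocyanide
Conditions: TsCl, quinoline, 75 °C, reduced pressure, product distilled into a cold trap
Reagents that add atoms: none
Why: Dehydration of an N-monosubstituted formamide to the isocyanide by a sulfonyl chloride and a high-boiling amine base, with the volatile product removed by distillation as it forms.

Step 8
Reactants: 8 (4R,5R)-4-(tert-butyldimethylsilyloxy)-5-methyloxepan-2-one; 10 methyl isocyanide
Product: 14 (3R,4R)-4-(tert-butyldimethylsilyloxy)-3-methyl-5-(1,3-oxazol-5-yl)pentan-1-ol, via isocyanomethyllithium 11 (not isolated), via isocyano ketone enolate 12 (not isolated), via 2-lithiooxazole 13 (not isolated)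
Conditions: 10 (2.5 equiv), n-BuLi (2.4 equiv), THF, −78 °C; 8 added slowly, −78 °C → 0 °C; AcOH, 0 °C → rt
Reagents that add atoms: none
Why: Isocyanomethyllithium 11 adds to the lactone carbonyl of 8, the tetrahedral alkoxide collapses with expulsion of the C6 alkoxide (this makes oxazole C4–C5), and a second equivalent of 11 removes the doubly activated proton between carbonyl and isocyanide to give enolate 12. The enolate oxygen of 12 then attacks the isocyanide carbon in a 5-endo-dig closure to the 2-lithiooxazole 13 (this makes O1–C2), an equilibrium that acetic acid drains by protonating C2 and the C6 alkoxide. The closest known reaction type is the Schöllkopf oxazole synthesis from α-metalated isocyanides and esters or lactones. No stereocentre is created, and C8 and C9 pass through unchanged because neither carries an acidic hydrogen. The selectivity needed is carbonyl addition ahead of deprotonation at the lactone α-carbon (C10 of the target), which would trigger E1cB loss of the C9 silyloxy group; it is secured by the small, strongly nucleophilic carbanion at −78 °C, by adding 8 to an excess of 11, and by the acylated product being held at once as enolate 12, which is directed away from the silyloxy-bearing carbon.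

Step 9
Reactants: 14 (3R,4R)-4-(tert-butyldimethylsilyloxy)-3-methyl-5-(1,3-oxazol-5-yl)pentan-1-ol
Product: 15 5-[(2R,3R)-2-(tert-butyldimethylsilyloxy)-5-iodo-3-methylpentyl]-1,3-oxazole
Conditions: I2, PPh3, imidazole, CH2Cl2, 0 °C → rt
Reagents that add atoms: iodine, II
Why: Appel-type iodination, in which the primary alcohol is activated as an alkoxyphosphonium ion and displaced by iodide in an SN2 step under conditions to which the silyl ether and the oxazole are inert.

Step 10
Reactants: 16 ethyl (Z)-3-iodoacrylate; 17 ethyl 2-[bis(2,2,2-trifluoroethoxy)phosphoryl]propanoate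
Product: 19 ethyl (2Z,4Z)-5-iodo-2-methylpenta-2,4-dienoate, via (Z)-3-iodoacrolein 18 (not isolated)
Conditions: i-Bu2AlH, CH2Cl2, −78 °C; MeOH then H2O, −78 °C → 0 °C; the dried cold solution of 18 added to 17, KN(SiMe3)2, 18-crown-6, THF, −78 °C
Reagents that add atoms: none
Why: Partial reduction of the ester at −78 °C followed by Still–Gennari olefination, in which the trifluoroethyl phosphonate under dissociating conditions eliminates rapidly from the kinetic adduct to give the (Z)-trisubstituted enoate, while the low temperature preserves the labile (Z)-iodoalkene.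

Step 11
Reactants: 15 5-[(2R,3R)-2-(tert-butyldimethylsilyloxy)-5-iodo-3-methylpentyl]-1,3-oxazole; 19 ethyl (2Z,4Z)-5-iodo-2-methylpenta-2,4-dienoate
Product: 21 ethyl (2Z,4Z,8R,9R)-9-(tert-butyldimethylsilyloxy)-2,8-dimethyl-10-(1,3-oxazol-5-yl)deca-2,4-dienoate, via alkylzinc iodide 20 (not isolated)
Conditions: Zn dust (activated with BrCH2CH2Br and Me3SiCl), DMF, rt; then 19, Pd(PPh3)4 (cat.), rt
Reagents that add atoms: none
Why: Direct insertion of activated zinc into the primary C–I bond followed by Negishi cross-coupling, in which oxidative addition of zerovalent palladium to the alkenyl iodide and reductive elimination both go with retention, so the 4Z geometry is transferred and the mild organozinc tolerates the ester, the silyl ether and the oxazole.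

Step 12
Reactants: 21 ethyl (2Z,4Z,8R,9R)-9-(tert-butyldimethylsilyloxy)-2,8-dimethyl-10-(1,3-oxazol-5-yl)deca-2,4-dienoate
Product: 22 (2Z,4Z,8R,9R)-9-(tert-butyldimethylsilyloxy)-2,8-dimethyl-10-(1,3-oxazol-5-yl)deca-2,4-dienoic acid
Conditions: LiOH·H2O, THF/MeOH/H2O, rt; then aqueous HCl to pH 4
Reagents that add atoms: lithium hydroxide, [Li+].[OH-]
Why: Saponification of the ethyl ester near room temperature should leave the hindered secondary silyl ether and the diene geometry unaffected.

Step 13
Reactants: 22 (2Z,4Z,8R,9R)-9-(tert-butyldimethylsilyloxy)-2,8-dimethyl-10-(1,3-oxazol-5-yl)deca-2,4-dienoic acid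
Product: 23 (2Z,4Z,8R,9R)-9-hydroxy-2,8-dimethyl-10-(1,3-oxazol-5-yl)deca-2,4-dienoic acid
Conditions: HF·pyridine, pyridine/THF, 0 °C → rt
Reagents that add atoms: none
Why: Fluoride-mediated desilylation driven by the strength of the Si–F bond, with buffered HF·pyridine chosen so that the dienoic acid is not exposed to a basic fluoride source.

Step 14
Reactants: 23 (2Z,4Z,8R,9R)-9-hydroxy-2,8-dimethyl-10-(1,3-oxazol-5-yl)deca-2,4-dienoic acid (two molecules)
Product: 26 (3Z,5Z,9R,10R,13Z,15Z,19R,20R)-3,9,13,19-tetramethyl-10,20-bis(1,3-oxazol-5-ylmethyl)-1,11-dioxacycloicosa-3,5,13,15-tetraene-2,12-dione, via mixed anhydride 24 (not isolated), via linear dimer anhydride 25 (not isolated)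
Conditions: 2,4,6-Cl3C6H2COCl, Et3N, THF, rt; then DMAP, toluene, rt, about 5 mM
Reagents that add atoms: none
Why: Yamaguchi macrolactonisation run as a cyclodimerisation, in which mixed anhydride 24 is acylated intermolecularly by the C9 hydroxyl of a second molecule because the alternative ten-membered monomeric lactone holding a (Z,Z)-diene is strained, and the linear dimer 25 then closes the unstrained twenty-membered ring with retention at C9 since only the acyl C–O bond is formed.

**Compound list**

1 | 4-methylanisole | COc1ccc(C)cc1 | starting material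
2 | 1-methoxy-4-methylcyclohexa-1,4-diene | COC1=CCC(C)=CC1 | intermediate
3 | 8-methyl-1,4-dioxaspiro[4.5]dec-7-ene | CC1=CCC2(CC1)OCCO2 | intermediate
4 | (−)-α-pinene-derived isopinocampheyl[(7R,8R)-8-methyl-1,4-dioxaspiro[4.5]decan-7-yl]borane | C[C@H]1[C@@H]2C[C@@H](C2(C)C)C[C@@H]1B[C@@H]3CC4(OCCO4)CC[C@H]3C | intermediate (not isolated)
5 | (7R,8R)-8-methyl-1,4-dioxaspiro[4.5]decan-7-ol | O[C@@H]1CC2(OCCO2)CC[C@H]1C | intermediate
6 | tert-butyldimethyl{[(7R,8R)-8-methyl-1,4-dioxaspiro[4.5]decan-7-yl]oxy}silane | CC(C)(C)[Si](C)(C)O[C@@H]1CC2(OCCO2)CC[C@H]1C | intermediate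
7 | (3R,4R)-3-(tert-butyldimethylsilyloxy)-4-methylcyclohexan-1-one | O=C1CC[C@@H](C)[C@@H](C1)O[Si](C)(C)C(C)(C)C | intermediate
8 | (4R,5R)-4-(tert-butyldimethylsilyloxy)-5-methyloxepan-2-one | O1CC[C@@H](C)[C@@H](CC1=O)O[Si](C)(C)C(C)(C)C | intermediate
9 | N-methylformamide | CNC=O | starting material
10 | methyl isocyanide | C[N+]#[C-] | intermediate
11 | isocyanomethyllithium | [Li]C[N+]#[C-] | intermediate (not isolated)
12 | dilithium alkoxide-enolate of (4R,5R)-4-(tert-butyldimethylsilyloxy)-7-hydroxy-1-isocyano-5-methylheptan-2-one | [Li+].[Li+].[O-]CC[C@@H](C)[C@@H](C/C([O-])=C/[N+]#[C-])O[Si](C)(C)C(C)(C)C | intermediate (not isolated)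
13 | lithium (3R,4R)-4-(tert-butyldimethylsilyloxy)-5-(2-lithio-1,3-oxazol-5-yl)-3-methylpentan-1-olate | [Li+].[O-]CC[C@@H](C)[C@@H](Cc1cnc([Li])o1)O[Si](C)(C)C(C)(C)C | intermediate (not isolated)
14 | (3R,4R)-4-(tert-butyldimethylsilyloxy)-3-methyl-5-(1,3-oxazol-5-yl)pentan-1-ol | OCC[C@@H](C)[C@@H](Cc1cnco1)O[Si](C)(C)C(C)(C)C | intermediate
15 | 5-[(2R,3R)-2-(tert-butyldimethylsilyloxy)-5-iodo-3-methylpentyl]-1,3-oxazole | ICC[C@@H](C)[C@@H](Cc1cnco1)O[Si](C)(C)C(C)(C)C | intermediate
16 | ethyl (Z)-3-iodoacrylate | CCOC(=O)/C=C\I | starting material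
17 | ethyl 2-[bis(2,2,2-trifluoroethoxy)phosphoryl]propanoate | CCOC(=O)C(C)P(=O)(OCC(F)(F)F)OCC(F)(F)F | starting material
18 | (Z)-3-iodoprop-2-enal | O=C/C=C\I | intermediate (not isolated)
19 | ethyl (2Z,4Z)-5-iodo-2-methylpenta-2,4-dienoate | CCOC(=O)/C(C)=C\C=C/I | intermediate
20 | [(3R,4R)-4-(tert-butyldimethylsilyloxy)-3-methyl-5-(1,3-oxazol-5-yl)pentyl]zinc iodide | I[Zn]CC[C@@H](C)[C@@H](Cc1cnco1)O[Si](C)(C)C(C)(C)C | intermediate (not isolated)
21 | ethyl (2Z,4Z,8R,9R)-9-(tert-butyldimethylsilyloxy)-2,8-dimethyl-10-(1,3-oxazol-5-yl)deca-2,4-dienoate | CCOC(=O)/C(C)=C\C=C/CC[C@@H](C)[C@@H](Cc1cnco1)O[Si](C)(C)C(C)(C)C | intermediate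
22 | (2Z,4Z,8R,9R)-9-(tert-butyldimethylsilyloxy)-2,8-dimethyl-10-(1,3-oxazol-5-yl)deca-2,4-dienoic acid | OC(=O)/C(C)=C\C=C/CC[C@@H](C)[C@@H](Cc1cnco1)O[Si](C)(C)C(C)(C)C | intermediate
23 | (2Z,4Z,8R,9R)-9-hydroxy-2,8-dimethyl-10-(1,3-oxazol-5-yl)deca-2,4-dienoic acid | OC(=O)/C(C)=C\C=C/CC[C@@H](C)[C@@H](Cc1cnco1)O | intermediate
24 | (2Z,4Z,8R,9R)-9-hydroxy-2,8-dimethyl-10-(1,3-oxazol-5-yl)deca-2,4-dienoic 2,4,6-trichlorobenzoic anhydride | O=C(OC(=O)c1c(Cl)cc(Cl)cc1Cl)/C(C)=C\C=C/CC[C@@H](C)[C@@H](Cc1cnco1)O | intermediate (not isolated)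
25 | 2,4,6-trichlorobenzoic mixed anhydride of the head-to-tail ester dimer of 23 | O[C@H](Cc1cnco1)[C@H](C)CC/C=C\C=C(C)/C(=O)O[C@H](Cc1cnco1)[C@H](C)CC/C=C\C=C(C)/C(=O)OC(=O)c1c(Cl)cc(Cl)cc1Cl | intermediate (not isolated)
26 | (3Z,5Z,9R,10R,13Z,15Z,19R,20R)-3,9,13,19-tetramethyl-10,20-bis(1,3-oxazol-5-ylmethyl)-1,11-dioxacycloicosa-3,5,13,15-tetraene-2,12-dione (CNP0414419.1) | C/C1=C/C=C\CC[C@@H](C)[C@@H](Cc2cnco2)OC(=O)/C(C)=C\C=C/CC[C@@H](C)[C@@H](Cc2cnco2)OC1=O | target

**Step count**

Total: 14 steps. Longest linear sequence: 12 steps from 4-methylanisole (steps 1–6, 8, 9, 11–14); steps 7 and 10 prepare the two side components.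

**Steps most likely to fail**

Step 6. The C2 methylene may migrate competitively in the peracid rearrangement, which would place the ring oxygen on the wrong side of the carbonyl and lower the supply of 8. The fallback sets out from ketone 7 and returns at lactone 8 by cleaving the C1–C6 bond through an enol ether instead of by migration. Kinetic deprotonation with LiN(i-Pr)2 in THF at −78 °C, which should occur at C6, away from the silyloxy-bearing side, and trapping with Me3SiCl would give (4R,5R)-5-(tert-butyldimethylsilyloxy)-4-methyl-1-(trimethylsilyloxy)cyclohex-1-ene F1. Ozonolysis in CH2Cl2/MeOH at −78 °C with NaBH4 work-up would give (3R,4R)-3-(tert-butyldimethylsilyloxy)-6-hydroxy-4-methylhexanoic acid F2. Yamaguchi lactonisation of the hydroxy acid would then close the seven-membered ring to 8.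

Step 8. Deprotonation of the lactone next to the carbonyl, followed by β-elimination of the silyloxy group, may outpace acyl addition of the isocyanide carbanion. The fallback sets out from lactone 8 and returns at oxazole alcohol 14 by building the same 5-substituted oxazole at the aldehyde oxidation level with a much weaker base. Reduction with i-Bu2AlH in CH2Cl2 at −78 °C would give the lactol (4R,5R)-4-(tert-butyldimethylsilyloxy)-5-methyloxepan-2-ol F3, which is in equilibrium with its open hydroxy aldehyde. A van Leusen oxazole synthesis (tosylmethyl isocyanide, K2CO3, MeOH, reflux) on that aldehyde would deliver 14 with the C6 hydroxyl already free.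

Step 14. The activated seco acid may partition among the monomeric lactone, the cyclic dimer and higher oligomers, so that the one-flask cyclodimerisation gives little of the 20-membered ring. The fallback sets out from acid 22 and returns at target 26 by forming the two ester bonds one after the other.

- Steglich esterification of 22 with 2-(trimethylsilyl)ethanol (EDC·HCl, DMAP, CH2Cl2) would give 2-(trimethylsilyl)ethyl (2Z,4Z,8R,9R)-9-(tert-butyldimethylsilyloxy)-2,8-dimethyl-10-(1,3-oxazol-5-yl)deca-2,4-dienoate F4.
- HF·pyridine would remove only the silyl ether to give 2-(trimethylsilyl)ethyl (2Z,4Z,8R,9R)-9-hydroxy-2,8-dimethyl-10-(1,3-oxazol-5-yl)deca-2,4-dienoate F5.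
- Intermolecular Yamaguchi esterification of a second portion of 22 with this alcohol would give the doubly protected linear ester dimer F6.
- Bu4NF in THF would cleave both the silyl ether and the silylethyl ester to the linear dimer hydroxy acid F7.
- Yamaguchi macrolactonisation under high dilution would close the ring to 26.

Further compounds
F1 | step 6 | (4R,5R)-5-(tert-butyldimethylsilyloxy)-4-methyl-1-(trimethylsilyloxy)cyclohex-1-ene | C[Si](C)(C)OC1=CC[C@@H](C)[C@@H](C1)O[Si](C)(C)C(C)(C)C
F2 | step 6 | (3R,4R)-3-(tert-butyldimethylsilyloxy)-6-hydroxy-4-methylhexanoic acid | OCC[C@@H](C)[C@@H](CC(O)=O)O[Si](C)(C)C(C)(C)C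
F3 | step 8 | (4R,5R)-4-(tert-butyldimethylsilyloxy)-5-methyloxepan-2-ol | O1CC[C@@H](C)[C@@H](CC1O)O[Si](C)(C)C(C)(C)C
F4 | step 14 | 2-(trimethylsilyl)ethyl (2Z,4Z,8R,9R)-9-(tert-butyldimethylsilyloxy)-2,8-dimethyl-10-(1,3-oxazol-5-yl)deca-2,4-dienoate | C[Si](C)(C)CCOC(=O)/C(C)=C\C=C/CC[C@@H](C)[C@@H](Cc1cnco1)O[Si](C)(C)C(C)(C)C
F5 | step 14 | 2-(trimethylsilyl)ethyl (2Z,4Z,8R,9R)-9-hydroxy-2,8-dimethyl-10-(1,3-oxazol-5-yl)deca-2,4-dienoate | C[Si](C)(C)CCOC(=O)/C(C)=C\C=C/CC[C@@H](C)[C@@H](Cc1cnco1)O
F6 | step 14 | linear ester dimer carrying the C9 tert-butyldimethylsilyl ether on one half and the 2-(trimethylsilyl)ethyl ester on the other | CC(C)(C)[Si](C)(C)O[C@H](Cc1cnco1)[C@H](C)CC/C=C\C=C(C)/C(=O)O[C@H](Cc1cnco1)[C@H](C)CC/C=C\C=C(C)/C(=O)OCC[Si](C)(C)C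
F7 | step 14 | linear ester dimer hydroxy acid | O[C@H](Cc1cnco1)[C@H](C)CC/C=C\C=C(C)/C(=O)O[C@H](Cc1cnco1)[C@H](C)CC/C=C\C=C(C)/C(=O)O
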